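The earlier runs and the new flask are simulated for an exercise.

**Counting charges.** Each substrate must take up 3 partners to reach triple product, so compare amounts before times. Divide the partner charge by 3 times the substrate charge: for winter this gives 0.733, and that ratio is the partner cover. Below one, the coupling partner is the limiting reagent for the full sequence.

| flask | substrate | coupling partner | remark | time |
|---|---|---|---|---|
| green | 0.040 M | 0.44 M | run made earlier |  |
| violet | 0.18 M | 0.44 M | run made earlier |  |
| spring | 0.060 M | 0.440 M |  | 4.0 d |
| noon | 0.10 M | 0.440 M |  | 4.0 d |
| dusk | 0.15 M | 0.440 M |  | 4.0 d |
| winter | 0.20 M | 0.440 M |  | 4.0 d |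

- green (time / d: triple product / %, substrate / %): 0.208: 6.5, 46.9; 0.500: 24.9, 17.7; 1.04: 30.0, 5.7; 1.67: 17.1, 0; 2.00: 10.8, 0.2; 3.00: 2.9, 0.7
- violet (time / d: triple product / %, substrate / %): 0.208: 4.8, 49.2; 0.333: 10.5, 36.6; 0.625: 16.7, 22.1; 1.04: 17.2, 13.9; 1.67: 11.5, 8.8; 3.00: 4.4, 5.9

(scatter of a reading: 1 percentage point)

- what was read earlier has a scatter of 1 percentage point, one standard deviation
- reactions considered so far: coupling partner + bis adduct -> triple product + released group; coupling partner + single product -> bis adduct + released group; triple product -> over-reaction product; substrate + coupling partner -> single product + released group
- "hardly changes" means that all values lie within two and a half points (for a concentration: within two and a half percent of the largest)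

- [triple product] at the end for spring, noon, dusk, winter, in this order
- the course of these numbers from the first flask to the last (rises, then falls / falls all the way / rises all the way / falls, then rises / hardly changes)

**Main step.** Take substrate + coupling partner first. Green's first reading has substrate falling at about 3.64 /d, which you can count as 14.6 turnovers in 4.0 d. This step makes no triple product, and it asks one partner per substrate, which winter's charge covers.

**Two couplings.** Add the next two steps and the demand triples. Now the ceiling on [triple product] climbs with the substrate charge up to 0.147 M, where the cover is one, and goes no higher beyond it. The earlier runs show the cover at work. Green, with a cover of 3.67, reads 0.7% substrate at 3.00 d, but violet, with 0.815, still reads 5.9%.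

**Over-reaction.** Now let triple product leave. Green's tail reads as a fall of about 1.33 /d, and I take that as a low estimate of the decay constant, since the tail may still be fed. Even so it gives 5.32 turnovers in 4.0 d. So I expect the end value to lean on late feed rather than on early coupling.

**My reckoning.** Spring, with a cover of 2.44, should finish its couplings early, so I expect its number to be small. Dusk, with 0.978, should run its partner down slowly and keep feeding late. Winter's cover lies lower, so I expect its partner to give out sooner and the row to rise, then fall, with its top at dusk. The forecast differs: it gave 5.000 × 10⁻⁴ M, 0.0012 M, 0.0031 M and 0.0042 M, with the course rises all the way: “I expect a rise overall”.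

**The flasks.** [Triple product] at 4.0 d reads 3.42 × 10⁻⁴ M, 0.00167 M, 0.00359 M and 0.00160 M, so the course is rises, then falls, turning at 0.15 M, under these equations.

    coupling partner + bis adduct → triple product + released group (k = 2.00 × 10⁻⁴ /M/s)
    coupling partner + single product → bis adduct + released group (k = 9.60 × 10⁻⁵ /M/s)
    triple product → over-reaction product (k = 2.40 × 10⁻⁵ /s)
    substrate + coupling partner → single product + released group (k = 1.00 × 10⁻⁴ /M/s)

In winter the partner stands at 0.858% of its charge at the end, beside 8.38% substrate and 21.8% single product. Each over-reaction product has cost 3 partners, so the cover caps its share of the substrate charge. Dusk's cover of 0.978 sits above the 95.8% found at 40.0 d, and winter's cover of 0.733 sits above its 57.6% at 40.0 d.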